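The readings are simulated from invented constants; noise was put on by code.

I started from a small charge: Thursday's flask held 0.088 M of substrate, and from its readings I had to say what zeta, theta and beta would show at 25 h.

the same everywhere: gas phase 7.5 mM (held)

| run | substrate | remark | time |
|---|---|---|---|
| Thursday's | 0.088 M | run made earlier |  |
| zeta | 0.080 M |  | 25 h |
| theta | 0.25 M |  | 25 h |
| beta | 0.80 M |  | 25 h |

- Thursday's (time / h: target / %, side product / %): 0.667: 0, 4; 1.50: 8, 11; 4.00: 13, 21; 8.00: 22, 44

(each reading ± 2 percentage points)

- at the start none of the gas phase is in solution
- the share counts what is present at the end, not what went on to other products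
- "hardly changes" means that all values lie within two and a half points (for a concentration: within two and a half percent of the largest)

* share of target in all that became target or side product for zeta, theta, beta, in this order
* the shape of the row from first to last (falls all the way / falls, then rises / hardly changes / rises all the way / rises, then falls)

I built the flask up one process at a time. First I took one step, substrate to side product at a rate proportional to [substrate]; such a flask has a share of zero, and Thursday's first reading, 0% target beside 4% side product, looked like that. Then I added the step to target and let [dissolved gas] stand at saturation. That step is then pseudo-first-order in substrate, so both rates scale with [substrate], their ratio does not depend on the charge, and the row is flat. The reading at 8.00 h gave 33.3%, with each reading scattered by 2 percentage points. I called this the read share, target over target plus side product in Thursday's flask at that one reading, and took it as a scattered mark for the level of the flat row, though it belongs to 8.00 h and not to 25 h.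

Last I let the gas enter at a finite pace. Thursday's pace, scaled by the charge, asks 2.20 mM h⁻¹ of gas in zeta and 22.0 mM h⁻¹ in beta, ten times as much, while a saturated solution holds 7.5 mM. So I expected the gas to fall behind as the charge grew and the share to drop with it, with zeta staying near the read share.

The forecast printed 34%, 26% and 15%, shape falls all the way, on the ground that “Target formation would then cap near the transfer limit, while the gas-free side route keeps scaling with substrate”. It agreed with me in direction and put numbers on the fall, which I had not.

The row came out at 23.5%, 21.9% and 18.3% for zeta, theta and beta, so it falls all the way, with zeta at 23.5% against the forecast's 34%.

    gas phase ⇌ dissolved gas, rate k1*(csat - [dissolved gas]) (kL = 8.40 × 10⁻⁴ s⁻¹)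
    substrate + dissolved gas ⇌ target (K = 150 L mol⁻¹, k = 0.00190 L mol⁻¹ s⁻¹)
    substrate → side product (k = 2.10 × 10⁻⁵ s⁻¹)
    target → over-reaction product (k = 2.00 × 10⁻⁸ s⁻¹)

In zeta, target stood at 22.2% after 12.5 h and 20.7% after 25.0 h, while side product rose from 51.2% to 67.6%. Zeta's share was 30.2% after 12.5 h, lower than the read share of 33.3% from Thursday's flask at 8.00 h, and 23.5% after 25 h.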